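Ring C is disconnected at C4–C4a. Ring A, as a 2-methoxyphenol, and ring B, as an arylpropiolate, are first joined through O1–C2 by oxa-Michael addition; the derived 3-aryloxy-3-arylacrylic acid is then closed by one intramolecular Friedel–Crafts acylation, which forms C4–C4a and the complete flavone core. The step exploits the position of O1 on C8a next to the methoxy-bearing C8: the aryloxy ring has a single free ortho carbon (future C4a), activated by the oxygens on C5 and C7, so the 5,7-dioxy-8-methoxy pattern cannot scramble to the 6-methoxy isomer. C3 hydroxylation, O-methylation and neutral hydrogenolysis of four benzyl ethers finish the route.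

Key step: step 11

Assumption: enol ether 14 and acid 15 are drawn as the Z isomers (carboxyl cis to the aryloxy group, the geometry needed for ring closure); any E isomer formed alongside is carried on unseparated, because the push–pull enol ether should equilibrate under the acidic acylation conditions of step 11.

Step 1
Reactants: 1 3,5-bis(benzyloxy)phenol
Product: 3 4,6-bis(benzyloxy)-2-hydroxybenzaldehyde, via hydroxymethylphenol 2 (not isolated)
Conditions: MgCl2, Et3N, (CH2O)n, MeCN, reflux; aq. HCl work-up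
Reagents that add atoms: paraformaldehyde (as formaldehyde), C=O
Why: Magnesium-mediated ortho-formylation, in which the magnesium phenoxide delivers formaldehyde only to the ortho carbon (both ortho sites of 1 are equivalent) and a second formaldehyde oxidises the hydroxymethyl intermediate by hydride transfer, leaving the benzyl ethers untouched.

Step 2
Reactants: 3 4,6-bis(benzyloxy)-2-hydroxybenzaldehyde
Product: 4 4,6-bis(benzyloxy)-2-(methoxymethoxy)benzaldehyde
Conditions: MOMCl, K2CO3, DMF, 0 °C to rt
Reagents that add atoms: chloromethyl methyl ether, COCCl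
Why: Williamson-type O-alkylation of the phenoxide gives an acetal that tolerates peracid and base and can later be removed without affecting benzyl ethers.

Step 3
Reactants: 4 4,6-bis(benzyloxy)-2-(methoxymethoxy)benzaldehyde
Product: 6 4,6-bis(benzyloxy)-2-(methoxymethoxy)phenol, via aryl formate 5 (not isolated)
Conditions: mCPBA, CH2Cl2, 0 °C to rt; excess peracid destroyed (aq. Na2S2O3 wash); then K2CO3 (cat.), MeOH, rt; product used directly
Reagents that add atoms: meta-chloroperoxybenzoic acid, OOC(=O)c1cccc(Cl)c1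
Why: Baeyer–Villiger (Dakin-type) oxidation, in which the electron-rich 2,4,6-trioxygenated aryl group migrates in preference to hydrogen and the resulting aryl formate is cleaved by transesterification with methanol.

Step 4
Reactants: 6 4,6-bis(benzyloxy)-2-(methoxymethoxy)phenol
Product: 7 1,5-bis(benzyloxy)-2-methoxy-3-(methoxymethoxy)benzene
Conditions: MeI, K2CO3, DMF, rt
Reagents that add atoms: iodomethane, CI
Why: Williamson O-methylation of the only free phenol installs the oxygen substituent that becomes the C8 methoxy group.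

Step 5
Reactants: 7 1,5-bis(benzyloxy)-2-methoxy-3-(methoxymethoxy)benzene
Product: 8 3,5-bis(benzyloxy)-2-methoxyphenol
Conditions: conc. HCl (cat.), MeOH/THF, 40 °C
Reagents that add atoms: none
Why: Acid-catalysed transacetalisation removes the MOM group as dimethoxymethane in methanol, conditions under which aryl benzyl and methyl ethers are stable and free formaldehyde is not released onto the electron-rich ring.

Step 6
Reactants: 9 2,4-dihydroxy-5-methoxybenzaldehyde
Product: 10 2,4-bis(benzyloxy)-5-methoxybenzaldehyde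
Conditions: BnBr, K2CO3, DMF, 60 °C
Reagents that add atoms: benzyl bromide, BrCc1ccccc1
Why: Double Williamson benzylation, with warming in DMF sufficient to alkylate the hydrogen-bonded 2-OH as well as the 4-OH.

Step 7
Reactants: 10 2,4-bis(benzyloxy)-5-methoxybenzaldehyde
Product: 11 1,5-bis(benzyloxy)-2-(2,2-dibromoethenyl)-4-methoxybenzene
Conditions: CBr4, PPh3, CH2Cl2, 0 °C
Reagents that add atoms: carbon tetrabromide, BrC(Br)(Br)Br
Why: First stage of the Corey–Fuchs reaction, a Wittig olefination of the aldehyde by the ylide Ph3P=CBr2 generated in the flask.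

Step 8
Reactants: 11 1,5-bis(benzyloxy)-2-(2,2-dibromoethenyl)-4-methoxybenzene
Product: 13 methyl 3-[2,4-bis(benzyloxy)-5-methoxyphenyl]prop-2-ynoate, via lithium acetylide 12 (not isolated)
Conditions: n-BuLi (2.1 equiv), THF, −78 °C; then ClCO2Me, −78 to 0 °C
Reagents that add atoms: methyl chloroformate, COC(Cl)=O
Why: Second stage of the Corey–Fuchs reaction, in which bromine–lithium exchange and elimination give the lithium acetylide, which is C-acylated by the chloroformate at low temperature before the benzyl ethers can be metalated.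

Step 9
Reactants: 8 3,5-bis(benzyloxy)-2-methoxyphenol; 13 methyl 3-[2,4-bis(benzyloxy)-5-methoxyphenyl]prop-2-ynoate
Product: 14 methyl (Z)-3-[3,5-bis(benzyloxy)-2-methoxyphenoxy]-3-[2,4-bis(benzyloxy)-5-methoxyphenyl]prop-2-enoate
Conditions: Cs2CO3 (0.5 equiv), DMF, 80–100 °C
Reagents that add atoms: none
Why: Base-mediated oxa-Michael addition of the phenoxide to the β-carbon of the ynoate forms the O1–C2 bond, anti addition placing the ester cis to the aryloxy group.

Step 10
Reactants: 14 methyl (Z)-3-[3,5-bis(benzyloxy)-2-methoxyphenoxy]-3-[2,4-bis(benzyloxy)-5-methoxyphenyl]prop-2-enoate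
Product: 15 (Z)-3-[3,5-bis(benzyloxy)-2-methoxyphenoxy]-3-[2,4-bis(benzyloxy)-5-methoxyphenyl]prop-2-enoic acid
Conditions: LiOH·H2O, THF/MeOH/H2O, rt to 40 °C; then 1 M HCl to pH 3–4, 0 °C
Reagents that add atoms: lithium hydroxide, [Li+].[OH-]
Why: Ester saponification by acyl–oxygen cleavage, the β-carbon of the vinylogous carbonate being much less electrophilic than the ester carbonyl and the cold, brief acidification sparing the enol ether.

Step 11
Reactants: 15 (Z)-3-[3,5-bis(benzyloxy)-2-methoxyphenoxy]-3-[2,4-bis(benzyloxy)-5-methoxyphenyl]prop-2-enoic acid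
Product: 17 5,7-bis(benzyloxy)-2-[2,4-bis(benzyloxy)-5-methoxyphenyl]-8-methoxy-4H-chromen-4-one, via mixed trifluoroacetic anhydride 16 (not isolated)
Conditions: TFAA (2–3 equiv), CH2Cl2, 0 °C to rt
Reagents that add atoms: none
Why: TFAA converts the acid into mixed anhydride 16, an acylium equivalent stabilised by the β-aryloxy enol ether, and the single free ortho carbon of the aryloxy ring attacks the acyl carbon, after which proton loss rearomatises ring A and gives the flavone. The closest known reaction type is the intramolecular Friedel–Crafts cyclodehydration of β-aryloxycinnamic acids to flavones. Ring C is closed by forming C4–C4a in a six-membered electrophilic aromatic substitution (6-exo-trig at the anhydride carbonyl), and no stereocentre is created. The step needs site selectivity for the ring A carbon over C6' of ring B and over a 6-methoxy isomer: the other ortho position of the aryloxy ring is blocked by OMe, the reacting carbon is ortho to O1 and to the C5 benzyloxy group and para to the C7 benzyloxy group, and chromone formation is favoured over the strained five-membered indenone. Any E enol ether should equilibrate through C3 protonation by the trifluoroacetic acid released, and the absence of strong protic or Lewis acid should keep all four benzyl ethers in place.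

Step 12
Reactants: 17 5,7-bis(benzyloxy)-2-[2,4-bis(benzyloxy)-5-methoxyphenyl]-8-methoxy-4H-chromen-4-one
Product: 19 5,7,2',4'-tetrakis(benzyloxy)-3-hydroxy-8,5'-dimethoxyflavone, via 2,3-epoxide 18 (not isolated)
Conditions: DMDO (acetone solution, excess), CH2Cl2, 0 °C to rt; evaporate; then p-TsOH·H2O (cat.), CH2Cl2, rt
Reagents that add atoms: dimethyldioxirane, CC1(C)OO1
Why: Electrophilic epoxidation of the C2=C3 enol ether double bond by the dioxirane, followed by acid-catalysed opening at C2 to an oxocarbenium ion and loss of the C3 proton, delivers the 3-hydroxyflavone under conditions that benzyl ethers tolerate.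

Step 13
Reactants: 19 5,7,2',4'-tetrakis(benzyloxy)-3-hydroxy-8,5'-dimethoxyflavone
Product: 20 5,7,2',4'-tetrakis(benzyloxy)-3,8,5'-trimethoxyflavone
Conditions: MeI, K2CO3, acetone, reflux
Reagents that add atoms: iodomethane, CI
Why: Williamson O-methylation of the only free hydroxyl, the acidic 3-OH enol.

Step 14
Reactants: 20 5,7,2',4'-tetrakis(benzyloxy)-3,8,5'-trimethoxyflavone
Product: 21 5,7,2',4'-tetrahydroxy-3,8,5'-trimethoxyflavone
Conditions: H2 (1 atm), Pd/C, EtOAc/MeOH, rt
Reagents that add atoms: none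
Why: Heterogeneous hydrogenolysis of the four aryl benzyl ethers under neutral conditions, which should neither reduce the chromone nor trigger Wessely–Moser isomerisation to the 6-methoxy isomer.

Compound list
1 | 3,5-bis(benzyloxy)phenol | Oc1cc(OCc2ccccc2)cc(OCc2ccccc2)c1 | starting material
2 | 3,5-bis(benzyloxy)-2-(hydroxymethyl)phenol (present as its magnesium salt) | OCc1c(O)cc(OCc2ccccc2)cc1OCc1ccccc1 | intermediate
3 | 4,6-bis(benzyloxy)-2-hydroxybenzaldehyde | O=Cc1c(O)cc(OCc2ccccc2)cc1OCc1ccccc1 | intermediate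
4 | 4,6-bis(benzyloxy)-2-(methoxymethoxy)benzaldehyde | O=Cc1c(OCOC)cc(OCc2ccccc2)cc1OCc1ccccc1 | intermediate
5 | 4,6-bis(benzyloxy)-2-(methoxymethoxy)phenyl formate | O=COc1c(OCOC)cc(OCc2ccccc2)cc1OCc1ccccc1 | intermediate
6 | 4,6-bis(benzyloxy)-2-(methoxymethoxy)phenol | Oc1c(OCOC)cc(OCc2ccccc2)cc1OCc1ccccc1 | intermediate
7 | 1,5-bis(benzyloxy)-2-methoxy-3-(methoxymethoxy)benzene | COCOc1cc(OCc2ccccc2)cc(OCc2ccccc2)c1OC | intermediate
8 | 3,5-bis(benzyloxy)-2-methoxyphenol | COc1c(O)cc(OCc2ccccc2)cc1OCc1ccccc1 | intermediate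
9 | 2,4-dihydroxy-5-methoxybenzaldehyde | COc1cc(C=O)c(O)cc1O | starting material
10 | 2,4-bis(benzyloxy)-5-methoxybenzaldehyde | COc1cc(C=O)c(OCc2ccccc2)cc1OCc1ccccc1 | intermediate
11 | 1,5-bis(benzyloxy)-2-(2,2-dibromoethenyl)-4-methoxybenzene | COc1cc(C=C(Br)Br)c(OCc2ccccc2)cc1OCc1ccccc1 | intermediate
12 | lithium [2,4-bis(benzyloxy)-5-methoxyphenyl]acetylide | [Li]C#Cc1cc(OC)c(OCc2ccccc2)cc1OCc1ccccc1 | intermediate
13 | methyl 3-[2,4-bis(benzyloxy)-5-methoxyphenyl]prop-2-ynoate | COC(=O)C#Cc1cc(OC)c(OCc2ccccc2)cc1OCc1ccccc1 | intermediate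
14 | methyl (Z)-3-[3,5-bis(benzyloxy)-2-methoxyphenoxy]-3-[2,4-bis(benzyloxy)-5-methoxyphenyl]prop-2-enoate | COC(=O)/C=C(\Oc1cc(OCc2ccccc2)cc(OCc2ccccc2)c1OC)c1cc(OC)c(OCc2ccccc2)cc1OCc1ccccc1 | intermediate
15 | (Z)-3-[3,5-bis(benzyloxy)-2-methoxyphenoxy]-3-[2,4-bis(benzyloxy)-5-methoxyphenyl]prop-2-enoic acid | OC(=O)/C=C(\Oc1cc(OCc2ccccc2)cc(OCc2ccccc2)c1OC)c1cc(OC)c(OCc2ccccc2)cc1OCc1ccccc1 | intermediate
16 | mixed anhydride of acid 15 and trifluoroacetic acid | FC(F)(F)C(=O)OC(=O)/C=C(\Oc1cc(OCc2ccccc2)cc(OCc2ccccc2)c1OC)c1cc(OC)c(OCc2ccccc2)cc1OCc1ccccc1 | intermediate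
17 | 5,7-bis(benzyloxy)-2-[2,4-bis(benzyloxy)-5-methoxyphenyl]-8-methoxy-4H-chromen-4-one (5,7,2',4'-tetrakis(benzyloxy)-8,5'-dimethoxyflavone) | COc1cc(-c2cc(=O)c3c(OCc4ccccc4)cc(OCc4ccccc4)c(OC)c3o2)c(OCc2ccccc2)cc1OCc1ccccc1 | intermediate
18 | 2,3-epoxy-5,7,2',4'-tetrakis(benzyloxy)-8,5'-dimethoxyflavan-4-one (racemic, epoxide necessarily cis-fused) | COc1cc(C23OC2C(=O)c2c(O3)c(OC)c(OCc3ccccc3)cc2OCc2ccccc2)c(OCc2ccccc2)cc1OCc1ccccc1 | intermediate
19 | 5,7,2',4'-tetrakis(benzyloxy)-3-hydroxy-8,5'-dimethoxyflavone | COc1cc(-c2oc3c(OC)c(OCc4ccccc4)cc(OCc4ccccc4)c3c(=O)c2O)c(OCc2ccccc2)cc1OCc1ccccc1 | intermediate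
20 | 5,7,2',4'-tetrakis(benzyloxy)-3,8,5'-trimethoxyflavone | COc1cc(-c2oc3c(OC)c(OCc4ccccc4)cc(OCc4ccccc4)c3c(=O)c2OC)c(OCc2ccccc2)cc1OCc1ccccc1 | intermediate
21 | 5,7,2',4'-tetrahydroxy-3,8,5'-trimethoxyflavone | COc1cc(-c2oc3c(OC)c(O)cc(O)c3c(=O)c2OC)c(O)cc1O | target

Total step count: 14.
Longest linear sequence: 11 steps (steps 1–5, then steps 9–14); the ring B branch (steps 6–8) joins at step 9.

Steps most likely to fail

Step 9. The conjugate addition may stall because the β-carbon of ynoate 13 is deactivated by the electron-rich, ortho-substituted aryl group and the phenoxide of 8 is hindered; forcing conditions could then lead to ester exchange or decomposition before the C–O bond forms. The fallback replaces the ester acceptor by a far more electrophilic aldehyde and adjusts the oxidation state afterwards. It sets out from dibromoolefin 11: treatment with n-BuLi in THF at −78 °C and trapping of the acetylide with DMF (buffered aqueous quench) should give 3-[2,4-bis(benzyloxy)-5-methoxyphenyl]prop-2-ynal F1. Phenol 8 should add to this ynal under mild base (K2CO3 cat., MeCN, rt) to give (Z)-3-[3,5-bis(benzyloxy)-2-methoxyphenoxy]-3-[2,4-bis(benzyloxy)-5-methoxyphenyl]prop-2-enal F2. Pinnick oxidation (NaClO2, NaH2PO4, 2-methyl-2-butene, t-BuOH/H2O) would then convert the enal directly to acid 15, where the route is rejoined without the saponification.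

Step 11. The trifluoroacetic acid released may strip benzyl ethers (above all the one at C5 once the carbonyl is in place), TFAA may C-trifluoroacetylate the electron-rich rings, or an E enol ether that fails to equilibrate may close onto ring B. The fallback abandons carbon-centred ring closure and forms ring C at O1–C2 from an ortho-hydroxyaryl ynone; regiochemistry stays unambiguous because only one phenolic oxygen is free. It sets out from phenol 8: magnesium-mediated ortho-formylation (MgCl2, Et3N, (CH2O)n, MeCN, reflux) at the only free ortho carbon should give 4,6-bis(benzyloxy)-2-hydroxy-3-methoxybenzaldehyde F3. Addition of excess lithium acetylide 12 (generated from 11 with n-BuLi, THF, −78 °C) would give racemic 1-[4,6-bis(benzyloxy)-2-hydroxy-3-methoxyphenyl]-3-[2,4-bis(benzyloxy)-5-methoxyphenyl]prop-2-yn-1-ol F4. Oxidation with MnO2 in CH2Cl2 would give 1-[4,6-bis(benzyloxy)-2-hydroxy-3-methoxyphenyl]-3-[2,4-bis(benzyloxy)-5-methoxyphenyl]prop-2-yn-1-one F5. Treatment with Et2NH in EtOH (amine conjugate addition, then 6-endo ring closure with loss of the amine) should deliver flavone 17, where the route is rejoined.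

Step 12. Epoxidation of the hindered C2=C3 bond, flanked by the ortho-substituted ring B, may be slow enough for the dioxirane to oxidise benzylic C–H bonds of the benzyl ethers or the electron-rich rings instead. The fallback replaces electrophilic oxidation by deprotonation, borylation and oxidation. It sets out from flavone 17: LDA in THF at −78 °C should remove the C3 proton to give 3-lithio-5,7,2',4'-tetrakis(benzyloxy)-8,5'-dimethoxyflavone F6, which is trapped with B(OMe)3 as dimethyl [5,7,2',4'-tetrakis(benzyloxy)-8,5'-dimethoxyflavon-3-yl]boronate F7. Oxidation with H2O2/AcOH would give flavonol 19, where the route is rejoined.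

Further compounds
F1 | step 9 | 3-[2,4-bis(benzyloxy)-5-methoxyphenyl]prop-2-ynal | O=CC#Cc1cc(OC)c(OCc2ccccc2)cc1OCc1ccccc1
F2 | step 9 | (Z)-3-[3,5-bis(benzyloxy)-2-methoxyphenoxy]-3-[2,4-bis(benzyloxy)-5-methoxyphenyl]prop-2-enal | O=C/C=C(\Oc1cc(OCc2ccccc2)cc(OCc2ccccc2)c1OC)c1cc(OC)c(OCc2ccccc2)cc1OCc1ccccc1
F3 | step 11 | 4,6-bis(benzyloxy)-2-hydroxy-3-methoxybenzaldehyde | O=Cc1c(O)c(OC)c(OCc2ccccc2)cc1OCc1ccccc1
F4 | step 11 | 1-[4,6-bis(benzyloxy)-2-hydroxy-3-methoxyphenyl]-3-[2,4-bis(benzyloxy)-5-methoxyphenyl]prop-2-yn-1-ol (racemic) | COc1cc(C#CC(O)c2c(O)c(OC)c(OCc3ccccc3)cc2OCc2ccccc2)c(OCc2ccccc2)cc1OCc1ccccc1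
F5 | step 11 | 1-[4,6-bis(benzyloxy)-2-hydroxy-3-methoxyphenyl]-3-[2,4-bis(benzyloxy)-5-methoxyphenyl]prop-2-yn-1-one | COc1cc(C#CC(=O)c2c(O)c(OC)c(OCc3ccccc3)cc2OCc2ccccc2)c(OCc2ccccc2)cc1OCc1ccccc1
F6 | step 12 | 3-lithio-5,7,2',4'-tetrakis(benzyloxy)-8,5'-dimethoxyflavone | [Li]c1c(-c2cc(OC)c(OCc3ccccc3)cc2OCc2ccccc2)oc2c(OC)c(OCc3ccccc3)cc(OCc3ccccc3)c2c1=O
F7 | step 12 | dimethyl [5,7,2',4'-tetrakis(benzyloxy)-8,5'-dimethoxyflavon-3-yl]boronate | COB(OC)c1c(-c2cc(OC)c(OCc3ccccc3)cc2OCc2ccccc2)oc2c(OC)c(OCc3ccccc3)cc(OCc3ccccc3)c2c1=O
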